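**Retrosynthetic overview**
- Last bond: the C9 tiglate, by acylation of the C9 alcohol of a bicyclic α-ketol.
- Key disconnection: C9–C10, C4–C5 and C3–O are cut together, giving an acyclic (S)-α-keto aldehyde triene plus 3-methylbut-2-enoic acid. In the forward sense ring B closes first (aldehyde carbon onto the central (E)-trisubstituted alkene) and ring A second (C5 cation onto the (E)-propenyl group, acid capture at C3), in one operation.
- Keto aldehyde ← chloromethyl ketone ← Weinreb amide ← Evans deconjugative alkylation (C6–C7 bond; sets C7, the only stereocentre carried into the cyclisation).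
- Dienyl bromide ← B-alkyl Suzuki coupling (C1–C10 bond) of (E)-3-iodo-2-methylprop-2-en-1-ol (from propargyl alcohol) with the 9-BBN adduct of (E)-penta-1,3-diene.

Convention: eremophilane numbering is used throughout, also for the acyclic precursors. Ring A = C1, C2, C3, C4, C5, C10; ring B = C5, C6, C7, C8, C9, C10; C14 = methyl on C5; C15 = methyl on C4; C11–C13 = isopropenyl on C7. The target is (3R,4R,5R,7S,9S,10R): a trans-decalin with the C3 ester, C4 methyl, C7 isopropenyl and C9 ester all equatorial and the C5 methyl axial.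

**Step 1**
Reactants: 1 prop-2-yn-1-ol
Product: 3 (E)-3-iodo-2-methylprop-2-en-1-ol, via alkenylalane 2 (not isolated)
Conditions: Me3Al (3 equiv), Cp2ZrCl2 (25 mol %), CH2Cl2, 0 °C to rt; then I2, THF, –30 °C; aq. K2CO3
Reagents that add atoms: trimethylaluminium C[Al](C)C; iodine II
Why: Negishi Cp2ZrCl2-catalysed carboalumination adds CH3 and Al syn across the alkyne (CH3 on the internal carbon), and iodinolysis of the C–Al bond with retention gives the (E)-vinyl iodide with CH2OH and I trans.

**Step 2**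
Reactants: 3 (E)-3-iodo-2-methylprop-2-en-1-ol; 4 (E)-penta-1,3-diene
Product: 6 (2E,6E)-2-methylocta-2,6-dien-1-ol, via alkylborane 5 (not isolated)
Conditions: 4, 9-BBN, THF, 0 °C to rt; then 3, PdCl2(dppf) (5 mol %), 3 M aq. NaOH, THF, 50 °C
Reagents that add atoms: none
Why: 9-BBN hydroborates only the terminal vinyl group of the diene, and the B-alkyl Suzuki–Miyaura coupling joins sp3 C1 to sp2 C10 with retention of both alkene geometries.

**Step 3**
Reactants: 6 (2E,6E)-2-methylocta-2,6-dien-1-ol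
Product: 7 (2E,6E)-1-bromo-2-methylocta-2,6-diene
Conditions: CBr4, PPh3, CH2Cl2, 0 °C
Reagents that add atoms: carbon tetrabromide BrC(Br)(Br)Br
Why: Appel bromination is an SN2 reaction at the primary allylic carbon under neutral conditions, so neither alkene migrates or isomerises.

**Step 4**
Reactants: 8 (S)-4-benzyl-1,3-oxazolidin-2-one; 9 3-methylbut-2-enoyl chloride
Product: 10 (S)-4-benzyl-3-(3-methylbut-2-enoyl)-1,3-oxazolidin-2-one
Conditions: n-BuLi, THF, –78 °C; then 9, –78 to 0 °C
Reagents that add atoms: none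
Why: N-acylation of the lithiated oxazolidinone (loading of the Evans auxiliary); the auxiliary stereocentre is untouched.

**Step 5**
Reactants: 10 (S)-4-benzyl-3-(3-methylbut-2-enoyl)-1,3-oxazolidin-2-one; 7 (2E,6E)-1-bromo-2-methylocta-2,6-diene
Product: 11 (4S)-4-benzyl-3-[(2S,4E,8E)-4-methyl-2-(prop-1-en-2-yl)deca-4,8-dienoyl]-1,3-oxazolidin-2-one
Conditions: NaN(SiMe3)2, THF, –78 °C; then 7, –78 to –30 °C
Reagents that add atoms: none
Why: Evans alkylation in its deconjugative form: γ-deprotonation gives the chelated Z-dienolate, which is alkylated at the α-carbon on the face opposite the benzyl group, creating C7 as (S) together with the isopropenyl group.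

**Step 6**
Reactants: 11 (4S)-4-benzyl-3-[(2S,4E,8E)-4-methyl-2-(prop-1-en-2-yl)deca-4,8-dienoyl]-1,3-oxazolidin-2-one
Product: 12 (2S,4E,8E)-N-methoxy-N,4-dimethyl-2-(prop-1-en-2-yl)deca-4,8-dienamide
Conditions: MeNHOMe·HCl, AlMe3, CH2Cl2, 0 °C to rt
Reagents that add atoms: N,O-dimethylhydroxylamine hydrochloride CNOC.Cl
Why: Transamination of the imide at the exocyclic carbonyl by Me(Cl)Al–N(OMe)Me (Weinreb amide formation) needs no base, so C7 is not epimerised.

**Step 7**
Reactants: 12 (2S,4E,8E)-N-methoxy-N,4-dimethyl-2-(prop-1-en-2-yl)deca-4,8-dienamide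
Product: 13 (3S,5E,9E)-1-chloro-5-methyl-3-(prop-1-en-2-yl)undeca-5,9-dien-2-one
Conditions: ICH2Cl, MeLi·LiBr, THF, –78 °C; aq. NH4Cl
Reagents that add atoms: chloroiodomethane ClCI
Why: LiCH2Cl, formed in situ by iodine–lithium exchange, adds once to the Weinreb amide (chelated tetrahedral intermediate; homologation to the α-chloromethyl ketone), and the weakly basic carbenoid leaves C7 intact.

**Step 8**
Reactants: 13 (3S,5E,9E)-1-chloro-5-methyl-3-(prop-1-en-2-yl)undeca-5,9-dien-2-one
Product: 15 (3S,5E,9E)-5-methyl-2-oxo-3-(prop-1-en-2-yl)undeca-5,9-dienal, via iodomethyl ketone 14 (not isolated)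
Conditions: NaI, NaHCO3, DMSO, rt; dried azeotropically (toluene) and used crude
Reagents that add atoms: dimethyl sulfoxide CS(C)=O
Why: Finkelstein exchange followed by Kornblum oxidation: DMSO displaces iodide at the primary α-keto carbon and the alkoxysulfonium salt collapses with bicarbonate to the aldehyde, the weak base sparing C7.

**Step 9**
Reactants: 15 (3S,5E,9E)-5-methyl-2-oxo-3-(prop-1-en-2-yl)undeca-5,9-dienal; 16 3-methylbut-2-enoic acid
Product: 17 (3R,4R,5R,7S,9S,10R)-9-hydroxy-8-oxoeremophil-11-en-3-yl 3-methylbut-2-enoate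
Conditions: Sc(OTf)3 (20 mol %), 16 (10 equiv), 2,6-di-tert-butyl-4-methylpyridine (30 mol %), 4 Å MS, CH2Cl2/EtNO2 4:1, 0.01 M in 15, –78 to –40 °C
Reagents that add atoms: none
Why: Proposed new method: Sc(OTf)3 chelates the s-cis 1,2-dicarbonyl unit so that the aldehyde carbon C9 is attacked by C10 of the (E)-trisubstituted alkene through a six-membered chair (Prins or glyoxylate-ene type step; isopropenyl on C7 and O9 both equatorial); the developing tertiary C5 cation is taken by C4 of the (E)-propenyl group anti to the new C9–C10 bond (Stork–Eschenmoser chair–chair anti addition, hence trans fusion with axial C5 methyl and axial H10); the incipient secondary C3 cation is captured by the carbonyl oxygen of 16 anti to the new C4–C5 bond, on the face away from the axial C5 methyl, which puts the C4 methyl and the C3 ester equatorial; the closest known reaction types are Lewis-acid glyoxylate-ene and Prins cyclisations, Johnson cation–olefin bicyclisations of (E,E)-dienes terminated by formic or trifluoroacetic acid, and Prins cyclisations terminated by acetic acid.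

**Step 10**
Reactants: 17 (3R,4R,5R,7S,9S,10R)-9-hydroxy-8-oxoeremophil-11-en-3-yl 3-methylbut-2-enoate; 18 (E)-2-methylbut-2-enoyl chloride
Product: 19 (3R,4R,5R,7S,9S,10R)-3-(3-methylbut-2-enoyloxy)-8-oxoeremophil-11-en-9-yl (E)-2-methylbut-2-enoate
Conditions: pyridine, DMAP (cat.), CH2Cl2, 0 °C to rt
Reagents that add atoms: none
Why: DMAP-catalysed O-acylation of the secondary α-ketol breaks no bond to C9, so the equatorial (9S) centre and the (E)-geometry of the tiglate are retained.

**Compound list**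
1 | prop-2-yn-1-ol | C#CCO | starting material
2 | (E)-[3-(dimethylalumanyloxy)-2-methylprop-1-en-1-yl]dimethylalumane | C/C(CO[Al](C)C)=C\[Al](C)C | intermediate
3 | (E)-3-iodo-2-methylprop-2-en-1-ol | OC/C(C)=C/I | intermediate
4 | (E)-penta-1,3-diene | C=C/C=C/C | starting material
5 | 9-[(E)-pent-3-en-1-yl]-9-borabicyclo[3.3.1]nonane | C/C=C/CCB1C2CCCC1CCC2 | intermediate
6 | (2E,6E)-2-methylocta-2,6-dien-1-ol | OC/C(C)=C/CC/C=C/C | intermediate
7 | (2E,6E)-1-bromo-2-methylocta-2,6-diene | BrC/C(C)=C/CC/C=C/C | intermediate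
8 | (S)-4-benzyl-1,3-oxazolidin-2-one | O=C1N[C@@H](Cc2ccccc2)CO1 | starting material
9 | 3-methylbut-2-enoyl chloride | CC(C)=CC(=O)Cl | starting material
10 | (S)-4-benzyl-3-(3-methylbut-2-enoyl)-1,3-oxazolidin-2-one | CC(C)=CC(=O)N1[C@@H](Cc2ccccc2)COC1=O | intermediate
11 | (4S)-4-benzyl-3-[(2S,4E,8E)-4-methyl-2-(prop-1-en-2-yl)deca-4,8-dienoyl]-1,3-oxazolidin-2-one | C=C(C)[C@@H](C(=O)N1[C@@H](Cc2ccccc2)COC1=O)C/C(C)=C/CC/C=C/C | intermediate
12 | (2S,4E,8E)-N-methoxy-N,4-dimethyl-2-(prop-1-en-2-yl)deca-4,8-dienamide | C=C(C)[C@@H](C(=O)N(C)OC)C/C(C)=C/CC/C=C/C | intermediate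
13 | (3S,5E,9E)-1-chloro-5-methyl-3-(prop-1-en-2-yl)undeca-5,9-dien-2-one | C=C(C)[C@@H](C(=O)CCl)C/C(C)=C/CC/C=C/C | intermediate
14 | (3S,5E,9E)-1-iodo-5-methyl-3-(prop-1-en-2-yl)undeca-5,9-dien-2-one | C=C(C)[C@@H](C(=O)CI)C/C(C)=C/CC/C=C/C | intermediate
15 | (3S,5E,9E)-5-methyl-2-oxo-3-(prop-1-en-2-yl)undeca-5,9-dienal | C=C(C)[C@@H](C(=O)C=O)C/C(C)=C/CC/C=C/C | intermediate
16 | 3-methylbut-2-enoic acid | CC(C)=CC(=O)O | starting material
17 | (3R,4R,5R,7S,9S,10R)-9-hydroxy-8-oxoeremophil-11-en-3-yl 3-methylbut-2-enoate (trans-decalin; C3 ester, C4 methyl, C7 isopropenyl and C9 OH equatorial) | C=C(C)[C@@H]1C[C@]2(C)[C@@H](C)[C@H](OC(=O)C=C(C)C)CC[C@H]2[C@H](O)C1=O | intermediate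
18 | (E)-2-methylbut-2-enoyl chloride | C/C=C(\C)C(=O)Cl | starting material
19 | (3R,4R,5R,7S,9S,10R)-3-(3-methylbut-2-enoyloxy)-8-oxoeremophil-11-en-9-yl (E)-2-methylbut-2-enoate, i.e. (1S,3S,4aR,5R,6R,8aR)-4a,5-dimethyl-6-[(3-methylbut-2-enoyl)oxy]-2-oxo-3-(prop-1-en-2-yl)decahydronaphthalen-1-yl (2E)-2-methylbut-2-enoate | C=C(C)[C@@H]1C[C@]2(C)[C@@H](C)[C@H](OC(=O)C=C(C)C)CC[C@H]2[C@H](OC(=O)/C(C)=C/C)C1=O | target

**Step count and risk**
Total steps: 10. Longest linear sequence: 9 steps (1 → 3 → 6 → 7 → 11 → 12 → 13 → 15 → 17 → 19).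

Most likely to fail, first: step 9. The C5 cation may be captured by the acid or lose a proton before ring A closes. The aldehyde may instead close a five-membered ring onto the isopropenyl group. A 1,2-hydride shift from C4 to C3 may compete with capture. Facial control by C7 alone may be modest; the minor isomer is a diastereomer and is removed by chromatography. Fallback: setting out from 15, the same Sc(OTf)3 bicyclisation is run with formic acid (20 equiv, –40 °C), the classical small terminating acid, in place of 16. This gives (3R,4R,5R,7S,9S,10R)-9-hydroxy-8-oxoeremophil-11-en-3-yl formate F1. Its C9 alcohol is acylated with 18 (pyridine, DMAP) to (3R,4R,5R,7S,9S,10R)-3-formyloxy-8-oxoeremophil-11-en-9-yl (E)-2-methylbut-2-enoate F2. The formate alone is cleaved (KHCO3, MeOH, 0 °C) to (3R,4R,5R,7S,9S,10R)-3-hydroxy-8-oxoeremophil-11-en-9-yl (E)-2-methylbut-2-enoate F3. Steglich esterification of F3 with 16 (DCC, DMAP, CH2Cl2) comes back to the route at 19.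

Second: step 8. The α-keto aldehyde carries an acidic, allylic C7–H, so DMSO/NaHCO3 may epimerise C7 or move the isopropenyl double bond into conjugation. Fallback: setting out from 12, addition of 2-lithio-1,3-dithiane (THF, –78 °C) gives (2S,4E,8E)-1-(1,3-dithian-2-yl)-4-methyl-2-(prop-1-en-2-yl)deca-4,8-dien-1-one F4. Unmasking with PhI(OCOCF3)2 and NaHCO3 in MeCN/H2O at 0 °C (a masked formyl anion in place of halide oxidation) comes back to the route at 15.

Third: step 5. The dienolate may react at the γ-carbon or give poor facial selectivity with the long dienyl bromide. Fallback: setting out from 3, Appel bromination (CBr4, PPh3) gives the small, highly reactive (E)-3-bromo-1-iodo-2-methylprop-1-ene F5. The dienolate of 10 (NaN(SiMe3)2, THF, –78 °C) is alkylated with F5 to (4S)-4-benzyl-3-[(2S,4E)-5-iodo-4-methyl-2-(prop-1-en-2-yl)pent-4-enoyl]-1,3-oxazolidin-2-one F6. The side chain is then attached after the stereocentre is set, by B-alkyl Suzuki coupling of F6 with borane 5 (from 4 and 9-BBN; PdCl2(dppf), K3PO4, DMF/THF/H2O, rt), which comes back to the route at 11.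

**Further compounds**
F1 | step 9 | (3R,4R,5R,7S,9S,10R)-9-hydroxy-8-oxoeremophil-11-en-3-yl formate | C=C(C)[C@@H]1C[C@]2(C)[C@@H](C)[C@H](OC=O)CC[C@H]2[C@H](O)C1=O
F2 | step 9 | (3R,4R,5R,7S,9S,10R)-3-formyloxy-8-oxoeremophil-11-en-9-yl (E)-2-methylbut-2-enoate | C=C(C)[C@@H]1C[C@]2(C)[C@@H](C)[C@H](OC=O)CC[C@H]2[C@H](OC(=O)/C(C)=C/C)C1=O
F3 | step 9 | (3R,4R,5R,7S,9S,10R)-3-hydroxy-8-oxoeremophil-11-en-9-yl (E)-2-methylbut-2-enoate | C=C(C)[C@@H]1C[C@]2(C)[C@@H](C)[C@H](O)CC[C@H]2[C@H](OC(=O)/C(C)=C/C)C1=O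
F4 | step 8 | (2S,4E,8E)-1-(1,3-dithian-2-yl)-4-methyl-2-(prop-1-en-2-yl)deca-4,8-dien-1-one | C=C(C)[C@@H](C(=O)C1SCCCS1)C/C(C)=C/CC/C=C/C
F5 | step 5 | (E)-3-bromo-1-iodo-2-methylprop-1-ene | BrC/C(C)=C/I
F6 | step 5 | (4S)-4-benzyl-3-[(2S,4E)-5-iodo-4-methyl-2-(prop-1-en-2-yl)pent-4-enoyl]-1,3-oxazolidin-2-one | C=C(C)[C@@H](C(=O)N1[C@@H](Cc2ccccc2)COC1=O)C/C(C)=C/I
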